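The dihydropyranone ring (O1–C2–C3–C4(=O)–C4a=C8a) is disconnected at O1–C8a and C4–C4a, so that its O1–C2–C3–C4(=O) arc is a β-lactone: cis-(3S,4R)-3,4-dimethyloxetan-2-one already holds both methyl stereocentres and the ring oxygen. In one operation an ortho-fluoroaryllithium (Li at the future C4a, F at C8a, lavandulyl in place) opens the lactone at its acyl carbon and the freed C2 alkoxide displaces fluoride. The four-membered ring thus grows by the two arene carbons into the cis-2,3-dimethylchromanone without touching C2 or C3. A carbene-catalysed annulation then adds the (S)-phenylpropanoate arm at C6, and Pd-catalysed dearomative prenylation at C8 finishes the target.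

Key step: step 6

Remark: chromanone numbering (O1, C2, C3, C4, C4a, C5–C8, C8a) is used throughout; "lavandulyl" is 5-methyl-2-(prop-1-en-2-yl)hex-4-en-1-yl; (R)-lavandulol and tert-butyl prenyl carbonate are taken as purchasable; each chiral catalyst is to be used in the enantiomeric series assumed to give the drawn configuration (except in step 10, where the ligand enantiomer is chosen by trial), and its mirror image is equally available.

Step 1
Reactants: 1 5-fluororesorcinol
Product: 2 1-fluoro-3,5-bis(methoxymethoxy)benzene
Conditions: MOMCl (2.4 equiv), iPr2NEt, CH2Cl2, 0 °C to rt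
Reagents that add atoms: chloromethyl methyl ether, COCCl
Why: Williamson-type O-alkylation of both phenols; the MOM ethers should survive the organometallic steps and come off later without protic acid.

Step 2
Reactants: 2 1-fluoro-3,5-bis(methoxymethoxy)benzene
Product: 3 2,4-dibromo-3-fluoro-1,5-bis(methoxymethoxy)benzene
Conditions: NBS (2.05 equiv), MeCN, 0 °C to rt
Reagents that add atoms: N-bromosuccinimide, O=C1CCC(=O)N1Br
Why: electrophilic aromatic bromination should go twice para to one OMOM group and ortho to the other (the two carbons flanking fluorine), as with 3,5-dialkoxytoluenes, leaving the more hindered carbon between the two OMOM groups as C–H.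

Step 3
Reactants: 4 (R)-lavandulol
Product: 5 (R)-lavandulyl iodide
Conditions: I2, PPh3, imidazole, CH2Cl2, 0 °C
Reagents that add atoms: iodine, II
Why: Appel iodination is an SN2 displacement at the primary carbon, so the adjacent stereocentre is not touched.

Step 4
Reactants: 3 2,4-dibromo-3-fluoro-1,5-bis(methoxymethoxy)benzene, 5 (R)-lavandulyl iodide
Product: 7 2-bromo-3-fluoro-1,5-bis(methoxymethoxy)-4-[(2S)-lavandulyl]benzene, via arylmagnesium chloride 6 (not isolated)
Conditions: iPrMgCl·LiCl (1.05 equiv), THF, −20 °C; then 5, Li2CuCl4 (5 mol%), NMP, −20 to 0 °C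
Reagents that add atoms: none
Why: halogen–magnesium exchange at one of the two equivalent C–Br bonds followed by copper-catalysed Kumada-type sp2–sp3 coupling with the primary iodide should give 7; the two-electron copper pathway avoids homoallyl-radical rearrangement and the lavandulyl stereocentre, β to the reacting carbon, is carried over unchanged.

Step 5
Reactants: 8 propionyl chloride, 9 acetaldehyde
Product: 11 (3S,4R)-3,4-dimethyloxetan-2-one, via methylketene 10 (not isolated)
Conditions: O-TMS-quinidine (10 mol%), LiClO4, iPr2NEt, CH2Cl2/Et2O, −78 °C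
Reagents that add atoms: none
Why: cinchona alkaloid/Lewis acid-catalysed acyl halide–aldehyde cyclocondensation (a ketene–aldehyde [2+2]); the alkaloid-bound ammonium enolate of methylketene adds to the lithium-activated aldehyde through a closed transition state, which should set both stereocentres as the cis lactone under catalyst control.

Step 6
Reactants: 7 2-bromo-3-fluoro-1,5-bis(methoxymethoxy)-4-[(2S)-lavandulyl]benzene, 11 (3S,4R)-3,4-dimethyloxetan-2-one
Product: 14 (2R,3S)-5,7-bis(methoxymethoxy)-2,3-dimethyl-8-[(2S)-lavandulyl]chroman-4-one, via aryllithium 12 (not isolated), via lithium keto-alkoxide 13 (not isolated)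
Conditions: n-BuLi (1.05 equiv), THF, −78 °C; cannulate into 11 (1.3 equiv), THF, −78 °C; then DMPU, −78 to 0 °C
Reagents that add atoms: none
Why: Bromine–lithium exchange gives the ortho-fluoroaryllithium 12, whose carbanion (the future C4a) adds to the strained lactone carbonyl; the oxetan-2-olate collapses by acyl–oxygen cleavage to the lithium β-keto alkoxide 13, and its oxygen, still bonded to C2, then displaces fluoride from C8a by intramolecular SNAr activated by the new ortho ketone. The closest known reaction types are the acyl substitution of β-lactones by organolithiums and the ring-opening/SNAr annulation of ortho-fluoroaryllithiums with epoxides and oxetanes; the net change is insertion of the C4a–C8a pair into the acyl–O bond, a two-atom ring expansion of the oxetan-2-one to the 2,3-dihydropyran-4-one. The one ring closure is a 6-exo addition–elimination of the alkoxide at the aryl C–F carbon through a Meisenheimer adduct. No new stereocentre is made: C2 never loses its C–O bond and C3 is not deprotonated, so the cis-(3S,4R) lactone is carried into the (2R,3S) chromanone, the less stable cis isomer that an equilibrating ring closure would not favour. The step needs carbonyl attack to beat α-deprotonation of the lactone and needs single addition, which −78 °C, inverse addition and the hindered di-ortho-substituted ketone should secure; it also needs SNAr to outrun retro-aldol cleavage of 13, which fluoride ortho to the carbonyl as the only leaving group and DMPU should secure.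

Step 7
Reactants: 14 (2R,3S)-5,7-bis(methoxymethoxy)-2,3-dimethyl-8-[(2S)-lavandulyl]chroman-4-one
Product: 15 (2R,3S)-5,7-dihydroxy-2,3-dimethyl-8-[(2S)-lavandulyl]chroman-4-one
Conditions: ZnBr2, n-PrSH, CH2Cl2, 0 °C, 15 min
Reagents that add atoms: none
Why: Lewis acid-assisted transfer of the methoxymethyl groups to the thiol cleaves both acetals without protic acid, which should avoid cyclisation of the lavandulyl alkene onto the phenol and epimerisation at C3.

Step 8
Reactants: 15 (2R,3S)-5,7-dihydroxy-2,3-dimethyl-8-[(2S)-lavandulyl]chroman-4-one, 16 3-phenylprop-2-ynal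
Product: 17 (2R,3S)-5-hydroxy-2,3-dimethyl-8-[(2S)-lavandulyl]chroman-4-one with a (4S)-4-phenyl-3,4-dihydro-2H-pyran-2-one ring fused at C6–C7 (lactone O on C7)
Conditions: aminoindanol-derived N-mesityl triazolium chloride (10 mol%), toluene, 40 °C
Reagents that add atoms: none
Why: NHC-catalysed redox-neutral annulation of an ynal with a stable enol (Coates–Claisen-type Michael addition–lactonisation via the cinnamoyl azolium): C6 is the only unsubstituted ring carbon, the free O7–H rather than the hydrogen-bonded O5–H should close the lactone (the O5 isomer would converge in step 9), and the chiral azolium shields one face of the acyl azolium so that the benzylic centre should form as S.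

Step 9
Reactants: 17 the C6–C7-fused lactone
Product: 19 (3S)-3-[(2R,3S)-5,7-dihydroxy-2,3-dimethyl-8-((2S)-lavandulyl)-4-oxochroman-6-yl]-3-phenylpropanoic acid, via dilithium carboxylate phenoxide 18 (not isolated)
Conditions: LiOH (2.2 equiv), THF/H2O, 0 °C; then 1 M HCl to pH 4, 0 °C
Reagents that add atoms: lithium hydroxide, [Li+].[OH-]
Why: acyl substitution at the aryl ester is fast at 0 °C, and the phenoxide formed lowers the acidity of C3–H, so the cis-chromanone should survive; cold, mild acidification should give the open hydroxy acid without relactonisation.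

Step 10
Reactants: 19 the dihydroxy acid, 20 tert-butyl prenyl carbonate
Product: 21 CNP0150579.2 (target)
Conditions: Pd2(dba)3·CHCl3 (2.5 mol%), DACH-phenyl ligand (7.5 mol%; whichever enantiomer delivers 21), CH2Cl2, 0 °C
Reagents that add atoms: none
Why: Tsuji–Trost allylic alkylation run as a dearomatisation: the carbonate ionises to π-prenyl-Pd and tert-butoxide; O-prenylation of carboxylate or phenol is reversible under Pd(0), whereas C-alkylation at C8 (ortho to O7, para to O5, with C6 shielded by its α-branched arm and C4a by the acyl group) gives the hydrogen-bonded vinylogous acid as the sink; attack at the less hindered allyl terminus gives the linear prenyl group, and the chiral ligand pocket should select the face of C8 and set the quaternary centre as S.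

Compound list
1 | 5-fluororesorcinol (5-fluorobenzene-1,3-diol) | Oc1cc(O)cc(F)c1 | starting material
2 | 1-fluoro-3,5-bis(methoxymethoxy)benzene | COCOc1cc(OCOC)cc(F)c1 | intermediate
3 | 2,4-dibromo-3-fluoro-1,5-bis(methoxymethoxy)benzene | COCOc1cc(OCOC)c(Br)c(F)c1Br | intermediate
4 | (R)-lavandulol | C=C(C)[C@@H](CC=C(C)C)CO | starting material
5 | (R)-lavandulyl iodide, (2R)-1-iodo-5-methyl-2-(prop-1-en-2-yl)hex-4-ene | C=C(C)[C@@H](CC=C(C)C)CI | intermediate
6 | [3-bromo-2-fluoro-4,6-bis(methoxymethoxy)phenyl]magnesium chloride | COCOc1cc(OCOC)c(Br)c(F)c1[Mg]Cl | intermediate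
7 | 2-bromo-3-fluoro-1,5-bis(methoxymethoxy)-4-[(2S)-lavandulyl]benzene | C=C(C)[C@@H](CC=C(C)C)Cc1c(F)c(Br)c(OCOC)cc1OCOC | intermediate
8 | propionyl chloride | CCC(=O)Cl | starting material
9 | acetaldehyde | CC=O | starting material
10 | methylketene | CC=C=O | intermediate
11 | (3S,4R)-3,4-dimethyloxetan-2-one (cis) | C[C@H]1OC(=O)[C@H]1C | intermediate
12 | aryllithium from 7 (Li in place of Br) | C=C(C)[C@@H](CC=C(C)C)Cc1c(F)c([Li])c(OCOC)cc1OCOC | intermediate
13 | lithium (2R,3S)-4-[2-fluoro-4,6-bis(methoxymethoxy)-3-((2S)-lavandulyl)phenyl]-3-methyl-4-oxobutan-2-olate | C=C(C)[C@@H](CC=C(C)C)Cc1c(F)c(C(=O)[C@@H](C)[C@@H](C)O[Li])c(OCOC)cc1OCOC | intermediate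
14 | (2R,3S)-5,7-bis(methoxymethoxy)-2,3-dimethyl-8-[(2S)-lavandulyl]chroman-4-one | C=C(C)[C@@H](CC=C(C)C)Cc1c(OCOC)cc(OCOC)c2c1O[C@H](C)[C@H](C)C2=O | intermediate
15 | (2R,3S)-5,7-dihydroxy-2,3-dimethyl-8-[(2S)-lavandulyl]chroman-4-one | C=C(C)[C@@H](CC=C(C)C)Cc1c(O)cc(O)c2c1O[C@H](C)[C@H](C)C2=O | intermediate
16 | 3-phenylprop-2-ynal | O=CC#Cc1ccccc1 | starting material
17 | (2R,3S)-5-hydroxy-2,3-dimethyl-8-[(2S)-lavandulyl]chroman-4-one with a (4S)-4-phenyl-3,4-dihydro-2H-pyran-2-one ring fused at C6–C7 (lactone O on C7) | C=C(C)[C@@H](CC=C(C)C)Cc1c2OC(=O)C[C@@H](c3ccccc3)c2c(O)c2c1O[C@H](C)[C@H](C)C2=O | intermediate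
18 | dilithium salt (carboxylate and 7-phenoxide) of 19 | C=C(C)[C@@H](CC=C(C)C)Cc1c([O-])c([C@@H](CC(=O)[O-])c2ccccc2)c(O)c2c1O[C@H](C)[C@H](C)C2=O.[Li+].[Li+] | intermediate
19 | (3S)-3-[(2R,3S)-5,7-dihydroxy-2,3-dimethyl-8-((2S)-lavandulyl)-4-oxochroman-6-yl]-3-phenylpropanoic acid | C=C(C)[C@@H](CC=C(C)C)Cc1c(O)c([C@@H](CC(=O)O)c2ccccc2)c(O)c2c1O[C@H](C)[C@H](C)C2=O | intermediate
20 | tert-butyl prenyl carbonate, tert-butyl (3-methylbut-2-en-1-yl) carbonate | CC(C)=CCOC(=O)OC(C)(C)C | starting material
21 | CNP0150579.2, (3S)-3-[(2R,3S,8S)-5-hydroxy-2,3-dimethyl-8-(3-methylbut-2-en-1-yl)-8-((2S)-lavandulyl)-4,7-dioxo-3,4,7,8-tetrahydro-2H-chromen-6-yl]-3-phenylpropanoic acid | C=C(C)[C@@H](CC=C(C)C)C[C@]1(CC=C(C)C)C(=O)C([C@@H](CC(=O)O)c2ccccc2)=C(O)C2=C1O[C@H](C)[C@H](C)C2=O | target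

Total step count: 10. Longest linear sequence: 8 steps (1, 2, 4, 6, 7, 8, 9, 10); steps 3 and 5 are one-step side branches.

Steps most likely to fail

Step 6. The aryllithium may deprotonate the lactone at its α-carbon instead of adding to the carbonyl, or lose lithium fluoride to an aryne on warming. The aldolate 13 may also undergo retro-aldol cleavage before the ring closes, which would erode the cis relationship and the enantiomeric purity. The fallback separates acylation from alkoxide formation and sets out from 11 (with 7), returning at 14. Lactone 11 is opened with N,O-dimethylhydroxylamine hydrochloride and iPrMgCl to (2S,3R)-3-hydroxy-N-methoxy-N,2-dimethylbutanamide F1, which is silylated (TBSCl, imidazole) to the silyl ether F2. Aryllithium 12, made from 7 as before, is acylated by F2 in a Weinreb ketone synthesis to give the β-silyloxy aryl ketone F3; no free alkoxide is present at this stage. Fluoride (TBAF, THF, 0 °C) then unmasks the alkoxide, which closes by the same SNAr to 14.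

Step 10. Facial selectivity at C8 may be poor, quaternisation may compete at C6, or the reaction may stall at reversible O-prenylation. The fallback drops catalyst control; it sets out from 19 and returns at 21. The polyanion of 19 is C-prenylated with prenyl bromide in cold aqueous KOH, a lupulone-type alkylation. The target 21 is then separated by chromatography from its diastereomer, the (8R) epimer F4; the separation is possible because four stereocentres are already fixed.

Step 8. The acyl-deactivated phenol may be too weak a nucleophile for the acyl azolium, the reaction may stop at O-acylation, or the enantioselectivity may be low. The fallback uses iminium catalysis; it sets out from 15 and returns at 17. Friedel–Crafts alkylation of 15 at C6 with (E)-cinnamaldehyde, catalysed by a diarylprolinol silyl ether and benzoic acid, gives the (4S)-4-phenylchroman-2-ol-type lactol F5 (hemiacetal on O7). Fétizon oxidation (Ag2CO3 on Celite) then converts the lactol to lactone 17.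

Further compounds
F1 | step 6 | (2S,3R)-3-hydroxy-N-methoxy-N,2-dimethylbutanamide | CON(C)C(=O)[C@@H](C)[C@@H](C)O
F2 | step 6 | (2S,3R)-3-(tert-butyldimethylsilyloxy)-N-methoxy-N,2-dimethylbutanamide | CON(C)C(=O)[C@@H](C)[C@@H](C)O[Si](C)(C)C(C)(C)C
F3 | step 6 | (2S,3R)-3-(tert-butyldimethylsilyloxy)-1-[2-fluoro-4,6-bis(methoxymethoxy)-3-((2S)-lavandulyl)phenyl]-2-methylbutan-1-one | C=C(C)[C@@H](CC=C(C)C)Cc1c(F)c(C(=O)[C@@H](C)[C@@H](C)O[Si](C)(C)C(C)(C)C)c(OCOC)cc1OCOC
F4 | step 10 | (8R) epimer of 21 | C=C(C)[C@@H](CC=C(C)C)C[C@@]1(CC=C(C)C)C(=O)C([C@@H](CC(=O)O)c2ccccc2)=C(O)C2=C1O[C@H](C)[C@H](C)C2=O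
F5 | step 8 | lactol of 17 (C=O of the lactone replaced by CH–OH, mixture at the hemiacetal carbon) | C=C(C)[C@@H](CC=C(C)C)Cc1c2OC(O)C[C@@H](c3ccccc3)c2c(O)c2c1O[C@H](C)[C@H](C)C2=O
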